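**Retrosynthetic overview**

1. The target is read as (−)-epicatechin-(4β→8)-(−)-epigallocatechin 3-O-gallate (upper unit 2R,3R,4R, 2,3-cis-3,4-trans; lower unit 2R,3R); the last step is hydrogenolysis of twelve benzyl ethers and of a bromine cap on upper C8.
2. Key disconnection: the bond from upper C4 (ring C) to lower C8 (ring A), made by a one-flask oxidative C–H/C–H coupling in which DDQ takes hydride from C4 of 8-bromo-tetra-O-benzylepicatechin and C8 of octa-O-benzyl-EGCG then captures the cation on the β face.
3. Enabling feature: upper C4 is benzylic to ring A, with O1 and O5 ortho and O7 para to its point of attachment, so its cation is an O-benzylated ortho/para-quinone methide; the 3α-OH and 2α-aryl group on ring C shield the α face, and lower C8 lies between O1 and O7 as the most nucleophilic free carbon of ring A.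
4. Ring order: no ring is formed in the route; rings A, B and C of the upper unit come intact from (−)-epicatechin, those of the lower unit from (−)-epigallocatechin, and the galloyl ring from 3,4,5-tris(benzyloxy)benzoic acid, which is esterified onto O3 of the lower unit before the coupling; only C4 is created as a stereocentre.
5. Temporary groups: benzyl ethers on all twelve phenols and bromine on upper C8 (stops self-condensation of the electrophile); the upper 3-OH stays free and the gallate ester is carried through.

Key step: step 5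

**Route**

Step 1
Reactants: 1 (−)-epicatechin
Product: 2 5,7,3',4'-tetra-O-benzyl-(−)-epicatechin
Conditions: BnBr (4.4 equiv), K2CO3, DMF, 0 °C → rt, Ar
Reagents that add atoms: benzyl bromide, BrCc1ccccc1
Why: Williamson etherification in which carbonate deprotonates only the four phenols, so the secondary 3-OH should stay free and C2/C3 are not touched.

Step 2
Reactants: 2 5,7,3',4'-tetra-O-benzyl-(−)-epicatechin
Product: 3 8-bromo-5,7,3',4'-tetra-O-benzyl-(−)-epicatechin
Conditions: NBS (1.0 equiv), CH2Cl2, −78 °C → rt
Reagents that add atoms: N-bromosuccinimide, O=C1CCC(=O)N1Br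
Why: Electrophilic aromatic bromination, a known reaction of this substrate class, in which C8 (between O1 and the 7-benzyloxy group) should react before the more hindered C6 and long before ring B.

Step 3
Reactants: 4 (−)-epigallocatechin
Product: 5 5,7,3',4',5'-penta-O-benzyl-(−)-epigallocatechin
Conditions: BnBr (5.5 equiv), K2CO3, degassed DMF, 0 °C → rt, Ar
Reagents that add atoms: benzyl bromide, BrCc1ccccc1
Why: Williamson etherification in which carbonate deprotonates only the five phenols, so the secondary 3-OH should stay free, while exclusion of oxygen protects the pyrogallol ring and the mild base leaves C2/C3 untouched.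

Step 4
Reactants: 5 5,7,3',4',5'-penta-O-benzyl-(−)-epigallocatechin; 6 3,4,5-tris(benzyloxy)benzoic acid
Product: 7 octa-O-benzyl-EGCG
Conditions: DCC (1.5 equiv), DMAP (0.3 equiv), CH2Cl2, 0 °C → rt
Reagents that add atoms: none
Why: Steglich esterification in which the acylpyridinium ion formed from the O-acylisourea acylates the only free hydroxyl, the axial 3-OH, at oxygen, so C3 keeps its configuration and the neutral conditions cannot open ring C or epimerise C2.

Step 5
Reactants: 3 8-bromo-5,7,3',4'-tetra-O-benzyl-(−)-epicatechin; 7 octa-O-benzyl-EGCG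
Product: 9 8-bromo-dodeca-O-benzyl-epicatechin-(4β→8)-EGCG, via flavan-4-yl cation 8 (not isolated)
Conditions: 3, DDQ (0.95 equiv), 4 Å MS, CH2Cl2, 0 °C → rt; then 7 (1.3 equiv), Yb(OTf)3 (10 mol %), −20 °C → rt
Reagents that add atoms: none
Why: Proposed new method: DDQ should abstract the pseudoaxial hydride from C4 of 3, which is benzylic to ring A and stabilised by the ortho oxygens O1 and O5 and the para oxygen O7, to give the O-benzylated quinone-methide cation 8 (resting as its ion pair or covalent C4–O adduct with the DDQH anion), and C8 of 7 should then attack this cation in a Friedel–Crafts alkylation with loss of the proton to DDQH−, so that two C–H bonds are joined in one flask. The closest known reaction types are the DDQ oxidation of benzylated flavan-3-ols at C4 in the presence of alcohols, the Lewis-acid coupling of the resulting C4 ethers with benzylated flavan-3-ol nucleophiles, and DDQ-mediated oxidative C–H arylation of benzylic ethers; what is new is that the DDQH anion serves as the leaving group in place of an added alcohol. No ring is closed in this step. The new stereocentre C4 is set by the substrate: the arene should approach the half-chair cation axially on the β face, anti to the pseudoaxial 3α-OH and away from the 2α-aryl group, giving the 3,4-trans (4β) bond. The step needs chemoselective oxidation, C8 over C6 attack on 7 and mono-coupling: the oxidant is used in slight deficit and consumed before 7 is added so that the C4 methylene of 7 never meets it, the bromine on C8 of 3 blocks self-condensation during the oxidation and chain growth on the product, C8 of 7 (between O1 and O7, tied back by ring C) is more nucleophilic and less hindered than C6 (between two benzyloxy groups), and the C4–H of the product is pseudoequatorial and not aligned for further hydride loss.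

Step 6
Reactants: 9 8-bromo-dodeca-O-benzyl-epicatechin-(4β→8)-EGCG
Product: 10 (−)-epicatechin-(4β→8)-(−)-epigallocatechin 3-O-gallate
Conditions: H2 (1 atm), Pd(OH)2/C, Et3N (1.1 equiv), THF/MeOH/H2O, rt; Sephadex LH-20
Reagents that add atoms: none
Why: Catalytic hydrogenolysis of the twelve aryl benzyl ethers together with hydrodebromination of the aryl bromide should leave the gallate ester, the C4–C8 bond, the ring C ethers and all five stereocentres untouched, while Et3N takes up the HBr that could otherwise cleave the acid-labile interflavan bond.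

**Compound list**

1 | (−)-epicatechin, (2R,3R)-2-(3,4-dihydroxyphenyl)chromane-3,5,7-triol | O[C@@H]1Cc2c(O)cc(O)cc2O[C@@H]1c1ccc(O)c(O)c1 | starting material
2 | 5,7,3',4'-tetra-O-benzyl-(−)-epicatechin (2R,3R; 3-OH free) | O[C@@H]1Cc2c(OCc3ccccc3)cc(OCc3ccccc3)cc2O[C@@H]1c1ccc(OCc2ccccc2)c(OCc2ccccc2)c1 | intermediate
3 | 8-bromo-5,7,3',4'-tetra-O-benzyl-(−)-epicatechin (2R,3R) | O[C@@H]1Cc2c(OCc3ccccc3)cc(OCc3ccccc3)c(Br)c2O[C@@H]1c1ccc(OCc2ccccc2)c(OCc2ccccc2)c1 | intermediate
4 | (−)-epigallocatechin, (2R,3R)-2-(3,4,5-trihydroxyphenyl)chromane-3,5,7-triol | O[C@@H]1Cc2c(O)cc(O)cc2O[C@@H]1c1cc(O)c(O)c(O)c1 | starting material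
5 | 5,7,3',4',5'-penta-O-benzyl-(−)-epigallocatechin (2R,3R; 3-OH free) | O[C@@H]1Cc2c(OCc3ccccc3)cc(OCc3ccccc3)cc2O[C@@H]1c1cc(OCc2ccccc2)c(OCc2ccccc2)c(OCc2ccccc2)c1 | intermediate
6 | 3,4,5-tris(benzyloxy)benzoic acid | OC(=O)c1cc(OCc2ccccc2)c(OCc2ccccc2)c(OCc2ccccc2)c1 | starting material
7 | octa-O-benzyl-EGCG: (2R,3R)-5,7-bis(benzyloxy)-2-[3,4,5-tris(benzyloxy)phenyl]chroman-3-yl 3,4,5-tris(benzyloxy)benzoate | O=C(O[C@@H]1Cc2c(OCc3ccccc3)cc(OCc3ccccc3)cc2O[C@@H]1c1cc(OCc2ccccc2)c(OCc2ccccc2)c(OCc2ccccc2)c1)c1cc(OCc2ccccc2)c(OCc2ccccc2)c(OCc2ccccc2)c1 | intermediate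
8 | C4 cation of 3 (2,3-cis configuration retained), as its ion pair with the DDQH anion | O[C@@H]1[CH+]c2c(OCc3ccccc3)cc(OCc3ccccc3)c(Br)c2O[C@@H]1c1ccc(OCc2ccccc2)c(OCc2ccccc2)c1.[O-]c1c(Cl)c(Cl)c(O)c(C#N)c1C#N | intermediate (not isolated)
9 | 8-bromo-dodeca-O-benzyl-epicatechin-(4β→8)-EGCG (upper unit 2,3-cis-3,4-trans with free 3-OH and Br on its C8; lower unit 2,3-cis with the tribenzylgalloyl ester on O3) | O=C(O[C@@H]1Cc2c(OCc3ccccc3)cc(OCc3ccccc3)c([C@H]3c4c(OCc5ccccc5)cc(OCc5ccccc5)c(Br)c4O[C@H](c4ccc(OCc5ccccc5)c(OCc5ccccc5)c4)[C@@H]3O)c2O[C@@H]1c1cc(OCc2ccccc2)c(OCc2ccccc2)c(OCc2ccccc2)c1)c1cc(OCc2ccccc2)c(OCc2ccccc2)c(OCc2ccccc2)c1 | intermediate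
10 | (−)-epicatechin-(4β→8)-(−)-epigallocatechin 3-O-gallate (upper unit 2R,3R,4R; lower unit 2R,3R) | O=C(O[C@@H]1Cc2c(O)cc(O)c([C@H]3c4c(O)cc(O)cc4O[C@H](c4ccc(O)c(O)c4)[C@@H]3O)c2O[C@@H]1c1cc(O)c(O)c(O)c1)c1cc(O)c(O)c(O)c1 | target

**Step count and risks**

Total step count: 6. Longest linear sequence: 4 (steps 1, 2, 5, 6 from (−)-epicatechin, or steps 3, 4, 5, 6 from (−)-epigallocatechin).

Steps most likely to fail:

Step 5 (proposed new method). Hydride abstraction from the bromine-deactivated ring A may be slow, so the cation or its DDQH adduct could decay by proton loss, capture by the free 3-OH of a second molecule or over-oxidation before the arene is added. The adduct may also fail to re-ionise, or traces of oxidant may attack 7. The fallback uses known chemistry and sets out from 3: DDQ with 2-ethoxyethanol in CH2Cl2 at rt should give 8-bromo-4β-(2-ethoxyethoxy)-5,7,3',4'-tetra-O-benzylepicatechin F1, which is isolated. Catalytic TMSOTf in CH2Cl2 at −78 °C in the presence of 7 should then effect the Friedel–Crafts coupling with the same β-face and C8 selectivity. The fallback returns to the route at 9.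

Step 3. Benzylation of the free pyrogallol and phloroglucinol rings under base may suffer air oxidation of the phenoxides, C-benzylation of ring A, incomplete etherification, or epimerisation at C2 through base-induced opening of ring C. The fallback sets out from 4 and keeps the phenols masked until each is alkylated. Ac2O in pyridine should give air-stable hexa-O-acetyl-(−)-epigallocatechin F2. BnBr and K2CO3 in DMF containing a limited amount of MeOH should then cleave the five aryl acetates and benzylate each phenoxide as it forms, a Jurd-type conversion of aryl acetates into benzyl ethers. The slower-reacting alkyl acetate should survive, giving 3-O-acetyl-5,7,3',4',5'-penta-O-benzyl-(−)-epigallocatechin F3. K2CO3 in MeOH/THF at rt should then remove the 3-acetate and give 5, where the fallback returns to the route.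

Step 6. Amine and bromide may inhibit the catalyst and leave the debenzylation incomplete; unbuffered HBr could cleave the interflavan bond; the free polyphenol may oxidise in air on work-up. The fallback sets out from 9 and separates the two reductions. Radical hydrodebromination with Bu3SnH and AIBN in toluene at 90 °C should give dodeca-O-benzyl-epicatechin-(4β→8)-EGCG F4. Hydrogenolysis over Pd(OH)2/C in THF/MeOH/H2O without amine should then give the target, so the fallback returns to the route at 10.

Further compounds
F1 | step 5 | 8-bromo-4β-(2-ethoxyethoxy)-5,7,3',4'-tetra-O-benzylepicatechin (2,3-cis-3,4-trans) | CCOCCO[C@H]1c2c(OCc3ccccc3)cc(OCc3ccccc3)c(Br)c2O[C@H](c2ccc(OCc3ccccc3)c(OCc3ccccc3)c2)[C@@H]1O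
F2 | step 3 | hexa-O-acetyl-(−)-epigallocatechin (2R,3R) | CC(=O)O[C@@H]1Cc2c(OC(C)=O)cc(OC(C)=O)cc2O[C@@H]1c1cc(OC(C)=O)c(OC(C)=O)c(OC(C)=O)c1
F3 | step 3 | 3-O-acetyl-5,7,3',4',5'-penta-O-benzyl-(−)-epigallocatechin (2R,3R) | CC(=O)O[C@@H]1Cc2c(OCc3ccccc3)cc(OCc3ccccc3)cc2O[C@@H]1c1cc(OCc2ccccc2)c(OCc2ccccc2)c(OCc2ccccc2)c1
F4 | step 6 | dodeca-O-benzyl-epicatechin-(4β→8)-EGCG (bromine-free analogue of 9) | O=C(O[C@@H]1Cc2c(OCc3ccccc3)cc(OCc3ccccc3)c([C@H]3c4c(OCc5ccccc5)cc(OCc5ccccc5)cc4O[C@H](c4ccc(OCc5ccccc5)c(OCc5ccccc5)c4)[C@@H]3O)c2O[C@@H]1c1cc(OCc2ccccc2)c(OCc2ccccc2)c(OCc2ccccc2)c1)c1cc(OCc2ccccc2)c(OCc2ccccc2)c(OCc2ccccc2)c1
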